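**Remark on the chemistry.** Ring atoms are numbered C1–C10 as in a germacrane: epoxide on C1/C10, methyl C14 on C10, ketone at C3, hydroxymethyl C15 on C4, lactone oxygen on C6, C11(=C13)–C12 on C7, ester oxygen on C8. "8α/8β" means the C8 oxygen is on the face of H7 or of C11. Assumption: the ring closure follows the closed, metal-bridged chair known for intermolecular additions of this allylmetal type. That chair gives the 8α-carbinol, and the route is written for that outcome.

## Analysis of the target

The target is a cyclodecane fused trans across C6–C7 to an α-methylene-γ-butyrolactone and fused across C1–C10 to an oxirane. The epoxide is cis (C2 and C9 on the same side), so it derives from a Z-configured C1=C10 olefin. There are seven stereocentres: C1 and C10 (epoxide), C4 (hydroxymethyl, α to the ketone), the contiguous triad C6–C7–C8, and C2 of the (R)-2-methylbutanoyl group. H6 and H7 are anti, and the C8 oxygen lies on the face of C11 (8β). C4 is 1,3-related to C6 and is separated from the epoxide by the C3 carbonyl. The C3 ketone is both a β-hydroxy ketone (towards C15: retro-aldol, dehydration, epimerisation of C4) and a β,γ-epoxy ketone (towards C1: base opens the epoxide by E1cB). The exocyclic enoate is a Michael acceptor, the epoxide is acid-labile, and before epoxidation the C1=C10 olefin can slip into conjugation with C3. The difficulty is to close a ten-membered ring that carries this much sensitive functionality and to relate C1/C10 to the distant C4/C6–C8 centres through the ring conformation alone. The strategy rests on one feature: C7 lies between the lactone carbon C6 and the carbinol C8 and carries C11. A 3-(bromomethyl)butenolide (O on C6, C7=C11, bromide on C13) is therefore a latent C7 nucleophile that creates the C11=C13 methylene as it bonds to a C8 aldehyde.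

## Retrosynthetic reasoning

**Epoxide last (34 from 33).** The two C–O bonds of the oxirane are cut first. The epoxide is the group least able to travel, and the Z-olefin of 33 is the only electron-rich olefin in the molecule. The forward step must deliver oxygen under neutral conditions to one face of the ring olefin.

**Ketone and hydroxyl unmasked late (33 from 32 from 31).** The C3 carbonyl is traced back to a dithioacetal and the C15 hydroxyl to a silyl ether. A free ketone would make C4 epimerisable and would invite loss of the C15 oxygen and conjugation of the olefin, so it stays masked through ring closure and esterification. The silyl ether is removed before the ketone is freed, so that fluoride never meets a β-silyloxy ketone.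

**Ester with inversion (31 from 29 and 30).** The C8–O bond is cut on the alkyl side. In the ring closure the lactone ring holds C6 trans to C13 across C7=C11, and a chair with the C9 chain equatorial then places the new oxygen anti to C6, which is 8α. The 8β ester is therefore made by Mitsunobu inversion with acid 30. This also means the α-stereocentre of 30 never passes through an activated acyl derivative.

**Ring closure (29 from 27).** The C7–C8 bond is cut. This is the only ring bond whose formation also makes two stereocentres and the α-methylene lactone, and both reacting groups (allylic bromide, aldehyde) tolerate the dithiane and silyl ether. The forward reaction must favour ring closure over intermolecular addition and must attack C7 anti to the C5 branch.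

**Aldehyde and bromide (27 from 26 from 25).** The β,γ-unsaturated aldehyde is generated in the last step before cyclisation, from the C8 silyl ether via the alcohol, because it cannot be stored.

**Butenolide (25 from 23 from 21 from 20).** The C13–Br bond is traced back to a C7 hydroxyl with allylic transposition, the lactone C–O bond to a hydroxy ester, and the C7–C11 bond to an aldehyde at C7 plus an acrylate α-anion equivalent. The aldehyde supplies the oxidation level that the bromomethylbutenolide needs. Everything is done after the organolithium chemistry, since a butenolide would not survive it.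

**Fragment union (20 from 19 from 17 and 7).** The C2–C3 bond is cut between a 2-lithio-1,3-dithiane and a Z-allylic bromide. This joins two fragments of similar size, fixes the ketone surrogate, and leaves the olefin geometry untouched (SN2 at a primary allylic carbon).

**Dithiane fragment (17 from 15 from 14 from 12 and 10; 12 from 11; 10 from 8 and 9).** The C3–C4 bond is cut. C6 comes from the chiral pool as lactone 11, whose carbonyl carbon becomes C15. The dithianyl carbon C3 is added to the lactone α-carbon anti to the C6 side chain, which sets C4. C3 arrives already at the aldehyde oxidation level and masked, so C4 is never α to a free aldehyde, and the C6 and C7 oxygens are differentiated from the start.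

**Z-olefin (7 from 6 from 5 from 4 from 2 from 1).** The C10–C14 bond is cut. Syn-carbocupration of ynoate 4 followed by protonation with retention fixes the methyl cis to the vinyl hydrogen, hence C2 and C9 cis, and gives the two chain ends in different oxidation states.

## Alternatives that were turned down

**Alternative 1: homoenolate ring closure at C5–C6.**
- Disconnection and key step: the ring is cut between C5 and C6. In cyclopropanol aldehyde A1 the three-membered ring spans C3, C4 and C5. A dialkylzinc base would form the zinc cyclopropoxide, which opens at the less substituted C3–C5 bond to a homoenolate (ketone at C3, zinc on C5) that adds to the C6 aldehyde and gives γ-hydroxy ketone A2.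
- For: ketone release and ring closure are one event, no dithioacetal is needed, and the C8 ester is carried through with its configuration already set. On the last point it is stronger than the chosen route, which needs a late inversion.
- Against: ketone homoenolates of zinc are weak nucleophiles towards aldehydes, and a ten-membered closure of this kind has no close model. The C6 carbinol forms without a cyclic organising element from the substrate. The C3 ketone appears under alkoxide conditions next to C4 and a β-silyloxy group. The aldehyde of A1 is α to C7, which bears the isopropenyl-type unit and is prone to epimerisation and olefin migration. After A2 the lactone still has to be built by selective oxidation of C12 next to an identically protected C15.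
- Comparison: the chosen route offers a bond-forming event with proven reactivity on both partners, and it forms the lactone's exocyclic olefin in the cyclisation itself.

**Alternative 2: ring unveiled by olefin cleavage.**
- Disconnection and key step: both carbonyls at C3 and C8 are traced to a tetrasubstituted C3=C8 olefin in bicyclic diene lactone A3, the Birch-type reduction product of an aromatic ring. Ozonolysis with reductive work-up of that olefin would give dione A4.
- For: no macrocyclisation is needed and the Z geometry of C1=C10 is guaranteed by the six-membered ring. On certainty of ring formation it is stronger than the chosen route.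
- Against: selectivity between the tetrasubstituted olefin, the trisubstituted olefin and the methylene lactone rests only on electron richness. A4 is a 1,6-diketone whose carbonyls are within transannular aldol reach. C7 is α to the C8 ketone and vinylogously activated by the lactone, so it would epimerise or the methylene would move into the ring. C8 must then be reduced chemo- and stereoselectively beside the C3 ketone.
- Comparison: the chosen route delivers C8 directly as a carbinol and keeps C3 masked, at the price of a medium-ring closure.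

**Alternative 3: allylboration ring closure at C8–C9.**
- Disconnection and key step: the ring is cut between C8 and C9. Lactone aldehyde A5 carries a secondary allylic pinacol boronate at C1. On warming it would add through C9 to the C8 aldehyde in a closed chair, move the olefin to C1=C10 and give alcohol A6.
- For: the step is thermal and reagent-free, and the boron chair transfers the C1 configuration to both C8 and the olefin geometry. On predictability at C8 it is stronger than the chosen route and could give 8β directly.
- Against: A5 needs an enantioenriched α-substituted allylboronate carried next to an aldehyde. That aldehyde sits on C7, β to the lactone oxygen on C6, so β-elimination and epimerisation threaten. A6 lacks C13, and the methylene would have to be added afterwards by enolate chemistry on a compound bearing a free C8 hydroxyl. The Z/E outcome depends on an axial preference that a forming ten-membered ring may override.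
- Comparison: the chosen route uses an aldehyde with no leaving group β to it, makes the Z-olefin separately and securely, and installs the methylene during ring closure.

Key step: step 18

## Route

Step 1
Reactants: 1 but-3-yn-1-ol
Product: 2 tert-butyl(but-3-yn-1-yloxy)dimethylsilane
Conditions: tBuMe2SiCl, imidazole, CH2Cl2, 0 °C → rt
Reagents that add atoms: tert-butylchlorodimethylsilane, CC(C)(C)[Si](C)(C)Cl
Why: Standard silylation of a primary alcohol; this ether marks the future C8 oxygen and is of intermediate lability among the silyl groups used.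

Step 2
Reactants: 2 tert-butyl(but-3-yn-1-yloxy)dimethylsilane
Product: 4 methyl 5-[(tert-butyldimethylsilyl)oxy]pent-2-ynoate, via lithium acetylide 3 (not isolated)
Conditions: nBuLi, THF, −78 °C; then ClCO2Me, −78 → 0 °C
Reagents that add atoms: methyl chloroformate, COC(=O)Cl; n-butyllithium, [Li]CCCC (lithium of 3 only)
Why: Deprotonation of the terminal alkyne and C-acylation of the acetylide with a chloroformate; the new carbonyl carbon becomes C2.

Step 3
Reactants: 4 methyl 5-[(tert-butyldimethylsilyl)oxy]pent-2-ynoate
Product: 5 methyl (2Z)-5-[(tert-butyldimethylsilyl)oxy]-3-methylpent-2-enoate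
Conditions: Me2CuLi (from CuI and MeLi), THF, −78 °C; MeOH quench at −78 °C
Reagents that add atoms: lithium dimethylcuprate, [Li+].C[Cu-]C
Why: Syn-carbocupration of the ynoate and protonation of the vinylcopper with retention place the new methyl (C14) cis to the vinyl hydrogen, so the C9 chain and the ester are cis (Z); the cold quench prevents equilibration through the allenoate.

Step 4
Reactants: 5 methyl (2Z)-5-[(tert-butyldimethylsilyl)oxy]-3-methylpent-2-enoate
Product: 6 (2Z)-5-[(tert-butyldimethylsilyl)oxy]-3-methylpent-2-en-1-ol
Conditions: iBu2AlH, CH2Cl2, −78 °C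
Reagents that add atoms: none
Why: 1,2-Reduction of the enoate by an aluminium hydride gives the allylic alcohol without touching the olefin geometry.

Step 5
Reactants: 6 (2Z)-5-[(tert-butyldimethylsilyl)oxy]-3-methylpent-2-en-1-ol
Product: 7 [(3Z)-5-bromo-3-methylpent-3-en-1-yl]oxy(tert-butyl)dimethylsilane
Conditions: CBr4, PPh3, CH2Cl2, 0 °C
Reagents that add atoms: carbon tetrabromide, BrC(Br)(Br)Br
Why: Appel bromination of a primary allylic alcohol proceeds by SN2 at C2 under neutral conditions, so the Z-olefin and the silyl ether are kept.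

Step 6
Reactants: 8 1,3-dithiane; 9 triphenylcarbenium tetrafluoroborate
Product: 10 1,3-dithian-2-ylium tetrafluoroborate
Conditions: CH2Cl2, reflux; filtration under argon
Reagents that add atoms: none
Why: Hydride abstraction from C2 of the dithiane by the trityl cation gives the sulfur-stabilised carbenium salt, which precipitates and serves as a masked formyl cation.

Step 7
Reactants: 11 (5R)-5-(hydroxymethyl)oxolan-2-one
Product: 12 (5R)-5-{[(triethylsilyl)oxy]methyl}oxolan-2-one
Conditions: Et3SiCl, imidazole, CH2Cl2, 0 °C
Reagents that add atoms: chlorotriethylsilane, CC[Si](CC)(CC)Cl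
Why: Silylation of the primary alcohol; the lactone carbon C5 is the future C6 and the triethylsilyl ether at the future C7 is the group that step 12 later converts directly into the aldehyde.

Step 8
Reactants: 12 (5R)-5-{[(triethylsilyl)oxy]methyl}oxolan-2-one; 10 1,3-dithian-2-ylium tetrafluoroborate
Product: 14 (3S,5R)-3-(1,3-dithian-2-yl)-5-{[(triethylsilyl)oxy]methyl}oxolan-2-one, via silyl ketene acetal 13 (not isolated)
Conditions: LiN(iPr)2, Me3SiCl, THF, −78 °C; solvent exchange to CH2Cl2; then 10, −78 → −40 °C
Reagents that add atoms: chlorotrimethylsilane, C[Si](C)(C)Cl (silyl group of 13 only)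
Why: Mukaiyama-type alkylation of an O-silyl ketene acetal by a dithio-stabilised carbenium ion; the electrophile approaches the planar C4 anti to the C6 side chain, giving the trans-3,5-disubstituted lactone and thereby C4 (S). C3 enters already masked at the aldehyde level, so C4 is never α to a free carbonyl outside the lactone.

Step 9
Reactants: 14 (3S,5R)-3-(1,3-dithian-2-yl)-5-{[(triethylsilyl)oxy]methyl}oxolan-2-one
Product: 15 (2S,4R)-2-(1,3-dithian-2-yl)-5-[(triethylsilyl)oxy]pentane-1,4-diol
Conditions: LiBH4, THF, 0 °C → rt
Reagents that add atoms: none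
Why: Borohydride reduction opens the lactone to the 1,4-diol; the former carbonyl carbon becomes C15 and the ring oxygen the C6 hydroxyl, with no epimerisable intermediate.

Step 10
Reactants: 15 (2S,4R)-2-(1,3-dithian-2-yl)-5-[(triethylsilyl)oxy]pentane-1,4-diol
Product: 17 2-[(2S,4R)-1-[(tert-butyldiphenylsilyl)oxy]-4,5-bis[(triethylsilyl)oxy]pentan-2-yl]-1,3-dithiane, via mono-silyl ether 16 (not isolated)
Conditions: tBuPh2SiCl, imidazole, DMF, 0 °C; then Et3SiCl, rt
Reagents that add atoms: tert-butylchlorodiphenylsilane, CC(C)(C)[Si](Cl)(c1ccccc1)c1ccccc1; chlorotriethylsilane, CC[Si](CC)(CC)Cl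
Why: The bulky silyl chloride takes the primary C15 hydroxyl and the secondary C6 hydroxyl is then capped; the graded lability (triethylsilyl at C6 and C7, tert-butyldimethylsilyl at C8, tert-butyldiphenylsilyl at C15) sets the order of the later unmaskings.

Step 11
Reactants: 17 2-[(2S,4R)-1-[(tert-butyldiphenylsilyl)oxy]-4,5-bis[(triethylsilyl)oxy]pentan-2-yl]-1,3-dithiane; 7 [(3Z)-5-bromo-3-methylpent-3-en-1-yl]oxy(tert-butyl)dimethylsilane
Product: 19 2-[(2S,4R)-1-[(tert-butyldiphenylsilyl)oxy]-4,5-bis[(triethylsilyl)oxy]pentan-2-yl]-2-[(2Z)-5-[(tert-butyldimethylsilyl)oxy]-3-methylpent-2-en-1-yl]-1,3-dithiane, via 2-lithiodithiane 18 (not isolated)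
Conditions: tBuLi, THF/HMPA, −78 °C; then 7, −78 → −40 °C
Reagents that add atoms: tert-butyllithium, [Li]C(C)(C)C (lithium of 18 only)
Why: Corey–Seebach umpolung: the hindered dithiane is lithiated at C3 and alkylated by the primary allylic bromide in an SN2 reaction that forms C2–C3 and keeps the Z-olefin. The silyl ether three atoms from the carbanion does not migrate, because the Brook equilibrium of such systems lies on the side of the dithiane anion.

Step 12
Reactants: 19 2-[(2S,4R)-1-[(tert-butyldiphenylsilyl)oxy]-4,5-bis[(triethylsilyl)oxy]pentan-2-yl]-2-[(2Z)-5-[(tert-butyldimethylsilyl)oxy]-3-methylpent-2-en-1-yl]-1,3-dithiane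
Product: 20 (2R,4S)-4-{2-[(2Z)-5-[(tert-butyldimethylsilyl)oxy]-3-methylpent-2-en-1-yl]-1,3-dithian-2-yl}-5-[(tert-butyldiphenylsilyl)oxy]-2-[(triethylsilyl)oxy]pentanal
Conditions: (COCl)2, DMSO, CH2Cl2, −78 → −40 °C; then Et3N, −78 → 0 °C
Reagents that add atoms: none
Why: Under Swern conditions a primary triethylsilyl ether is cleaved in situ and oxidised directly to the aldehyde, while secondary triethylsilyl, tert-butyldimethylsilyl and tert-butyldiphenylsilyl ethers stay; this gives the C7 aldehyde in one operation and it is used crude.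

Step 13
Reactants: 20 (2R,4S)-4-{2-[(2Z)-5-[(tert-butyldimethylsilyl)oxy]-3-methylpent-2-en-1-yl]-1,3-dithian-2-yl}-5-[(tert-butyldiphenylsilyl)oxy]-2-[(triethylsilyl)oxy]pentanal
Product: 21 methyl (3RS,4R,6S)-6-{2-[(2Z)-5-[(tert-butyldimethylsilyl)oxy]-3-methylpent-2-en-1-yl]-1,3-dithian-2-yl}-7-[(tert-butyldiphenylsilyl)oxy]-3-hydroxy-2-methylidene-4-[(triethylsilyl)oxy]heptanoate
Conditions: iBu2AlH, HMPA, methyl propiolate, THF, 0 °C; then 20, 0 °C → rt
Reagents that add atoms: methyl propiolate, C#CC(=O)OC
Why: Hydroalumination of the propiolate gives an α-aluminoacrylate that adds to the aldehyde and delivers the Morita–Baylis–Hillman-type adduct (C7–C11 bond) without an amine base, so the α-silyloxy aldehyde does not epimerise at C6. The configuration of the new C7 carbinol is irrelevant because C7 becomes trigonal in step 15.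

Step 14
Reactants: 21 methyl (3RS,4R,6S)-6-{2-[(2Z)-5-[(tert-butyldimethylsilyl)oxy]-3-methylpent-2-en-1-yl]-1,3-dithian-2-yl}-7-[(tert-butyldiphenylsilyl)oxy]-3-hydroxy-2-methylidene-4-[(triethylsilyl)oxy]heptanoate
Product: 23 (4RS,5R)-5-[(2S)-2-{2-[(2Z)-5-[(tert-butyldimethylsilyl)oxy]-3-methylpent-2-en-1-yl]-1,3-dithian-2-yl}-3-[(tert-butyldiphenylsilyl)oxy]propyl]-4-hydroxy-3-methylideneoxolan-2-one, via hydroxy ester 22 (not isolated)
Conditions: HF·pyridine, pyridine, THF, 0 °C; then CSA (cat.), CH2Cl2, rt
Reagents that add atoms: none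
Why: Buffered fluoride removes the secondary triethylsilyl ether faster than the two bulkier primary silyl ethers, and acid-catalysed transesterification then closes the five-membered lactone from the C6 hydroxyl (the C7 hydroxyl could only give a four-membered ring).

Step 15
Reactants: 23 (4RS,5R)-5-[(2S)-2-{2-[(2Z)-5-[(tert-butyldimethylsilyl)oxy]-3-methylpent-2-en-1-yl]-1,3-dithian-2-yl}-3-[(tert-butyldiphenylsilyl)oxy]propyl]-4-hydroxy-3-methylideneoxolan-2-one
Product: 25 (5R)-3-(bromomethyl)-5-[(2S)-2-{2-[(2Z)-5-[(tert-butyldimethylsilyl)oxy]-3-methylpent-2-en-1-yl]-1,3-dithian-2-yl}-3-[(tert-butyldiphenylsilyl)oxy]propyl]furan-2(5H)-one, via allylic mesylate 24 (not isolated)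
Conditions: (MeSO2)2O, iPr2NEt, CH2Cl2, −20 °C; then LiBr, THF, 0 °C → rt
Reagents that add atoms: methanesulfonic anhydride, CS(=O)(=O)OS(C)(=O)=O (sulfonyl group of 24 only); lithium bromide, [Li+].[Br-]
Why: Sulfonylation of the allylic alcohol and SN2′ displacement by bromide at C13 move the olefin into the ring (C7=C11), the conjugated and thermodynamically preferred isomer; both C7 epimers converge. No oxidant or strong acid is used, so the dithiane and silyl ethers survive.

Step 16
Reactants: 25 (5R)-3-(bromomethyl)-5-[(2S)-2-{2-[(2Z)-5-[(tert-butyldimethylsilyl)oxy]-3-methylpent-2-en-1-yl]-1,3-dithian-2-yl}-3-[(tert-butyldiphenylsilyl)oxy]propyl]furan-2(5H)-one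
Product: 26 (5R)-3-(bromomethyl)-5-[(2S)-3-[(tert-butyldiphenylsilyl)oxy]-2-{2-[(2Z)-5-hydroxy-3-methylpent-2-en-1-yl]-1,3-dithian-2-yl}propyl]furan-2(5H)-one
Conditions: HF·pyridine, pyridine, THF, 0 °C → rt
Reagents that add atoms: none
Why: Fluoride-mediated desilylation distinguishes the primary tert-butyldimethylsilyl ether at C8 from the much slower tert-butyldiphenylsilyl ether at C15; the weakly nucleophilic, mildly acidic medium leaves the allylic bromide and the butenolide untouched.

Step 17
Reactants: 26 (5R)-3-(bromomethyl)-5-[(2S)-3-[(tert-butyldiphenylsilyl)oxy]-2-{2-[(2Z)-5-hydroxy-3-methylpent-2-en-1-yl]-1,3-dithian-2-yl}propyl]furan-2(5H)-one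
Product: 27 (3Z)-5-{2-[(2S)-1-[(2R)-4-(bromomethyl)-5-oxo-2,5-dihydrofuran-2-yl]-3-[(tert-butyldiphenylsilyl)oxy]propan-2-yl]-1,3-dithian-2-yl}-3-methylpent-3-enal
Conditions: Dess–Martin periodinane, NaHCO3, CH2Cl2, 0 °C; used at once
Reagents that add atoms: none
Why: Dess–Martin oxidation is neutral when buffered and amine-free, so the β,γ-unsaturated aldehyde does not move into conjugation and the allylic bromide is not quaternised.

Step 18
Reactants: 27 (3Z)-5-{2-[(2S)-1-[(2R)-4-(bromomethyl)-5-oxo-2,5-dihydrofuran-2-yl]-3-[(tert-butyldiphenylsilyl)oxy]propan-2-yl]-1,3-dithian-2-yl}-3-methylpent-3-enal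
Product: 29 (1(10)Z,4S,6R,7R,8S)-15-[(tert-butyldiphenylsilyl)oxy]-8-hydroxy-3,3-(propane-1,3-diyldisulfanediyl)germacra-1(10),11(13)-dien-12,6-olide, via allylindium dibromide 28 (not isolated)
Conditions: In powder, THF/H2O (4:1), 25 °C; 27 added slowly to a final 0.002 M
Reagents that add atoms: indium, [In] (metal of 28 only)
Why: Indium inserts into the allylic C13–Br bond of 27 to give the σ-allylindium 28 (trivalent indium), which adds through its γ-carbon C7 to the C8 aldehyde in a six-membered, metal-bridged transition state (SE2′ allylation), so that C7–C8 forms, the olefin moves from C7=C11 to C11=C13 and the butenolide becomes the α-methylene lactone. The closest known reaction types are the Barbier additions of 3-(bromomethyl)butenolides to aldehydes mediated by indium, zinc or chromium, and the Barbier and Nozaki–Hiyama closures of 2-(bromomethyl)acrylates onto tethered aldehydes that give ten-membered rings; this step combines the two. The ten-membered carbocycle closes in the 10-exo-trig mode at the aldehyde carbon, with the allyl unit reacting with transposition so that C7 and not C13 enters the ring. C7 is controlled by the C6 stereocentre: the aldehyde reaches the butenolide face opposite the C5 branch, which gives the trans-fused lactone (H6 and H7 anti). C8 is controlled by the chair: the lactone ring holds C6 trans to C13 across C7=C11 (an E-type allylmetal), and with the C9 chain equatorial the new oxygen comes out anti to C6, that is 8α (8S), which is why step 19 is written as an inversion (the opposite outcome at C8 would simply turn step 19 into an acylation with retention). The step needs ring closure to outrun intermolecular addition and protonation of 28, which slow addition, high dilution and the fast addition of allylindium species to aldehydes in water should secure. It also needs the aldehyde to stay unconjugated, which the neutral medium secures; the dithiane, lactone and silyl ether are inert to the organoindium.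

Step 19
Reactants: 29 (1(10)Z,4S,6R,7R,8S)-15-[(tert-butyldiphenylsilyl)oxy]-8-hydroxy-3,3-(propane-1,3-diyldisulfanediyl)germacra-1(10),11(13)-dien-12,6-olide; 30 (2R)-2-methylbutanoic acid
Product: 31 (1(10)Z,4S,6R,7S,8R)-15-[(tert-butyldiphenylsilyl)oxy]-8-{[(2R)-2-methylbutanoyl]oxy}-3,3-(propane-1,3-diyldisulfanediyl)germacra-1(10),11(13)-dien-12,6-olide
Conditions: PPh3, iPrO2CN=NCO2iPr, toluene, 0 °C → rt
Reagents that add atoms: none
Why: Mitsunobu esterification: the carboxylate displaces the C8 oxyphosphonium by SN2, turning 8α-OH into the 8β-ester. The acid acts as nucleophile, so its α-stereocentre is never activated and cannot racemise (the C7 descriptor changes from R to S only because the substituent priorities change).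

Step 20
Reactants: 31 (1(10)Z,4S,6R,7S,8R)-15-[(tert-butyldiphenylsilyl)oxy]-8-{[(2R)-2-methylbutanoyl]oxy}-3,3-(propane-1,3-diyldisulfanediyl)germacra-1(10),11(13)-dien-12,6-olide
Product: 32 (1(10)Z,4S,6R,7S,8R)-15-hydroxy-8-{[(2R)-2-methylbutanoyl]oxy}-3,3-(propane-1,3-diyldisulfanediyl)germacra-1(10),11(13)-dien-12,6-olide
Conditions: HF·pyridine, THF, 0 °C → rt
Reagents that add atoms: none
Why: Fluoride cleavage of the primary silyl ether is done while C3 is still a dithioacetal, so no β-silyloxy or β-hydroxy ketone is exposed to the reagent; ester, lactone and dithiane are stable to it.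

Step 21
Reactants: 32 (1(10)Z,4S,6R,7S,8R)-15-hydroxy-8-{[(2R)-2-methylbutanoyl]oxy}-3,3-(propane-1,3-diyldisulfanediyl)germacra-1(10),11(13)-dien-12,6-olide
Product: 33 (1(10)Z,4S,6R,7S,8R)-15-hydroxy-8-{[(2R)-2-methylbutanoyl]oxy}-3-oxogermacra-1(10),11(13)-dien-12,6-olide
Conditions: PhI(O2CCF3)2, NaHCO3, MeCN/H2O (9:1), 0 °C
Reagents that add atoms: water, O
Why: Oxidative dithioacetal hydrolysis with a trivalent iodine reagent: sulfur is activated, water adds to the thionium ion and the ketone is released within minutes. Buffering keeps the β,γ-olefin out of conjugation and spares C4, and isolated olefins, alcohols and esters tolerate the reagent.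

Step 22
Reactants: 33 (1(10)Z,4S,6R,7S,8R)-15-hydroxy-8-{[(2R)-2-methylbutanoyl]oxy}-3-oxogermacra-1(10),11(13)-dien-12,6-olide
Product: 34 (1R,4S,6R,7S,8R,10S)-1,10-epoxy-15-hydroxy-8-{[(2R)-2-methylbutanoyl]oxy}-3-oxogermacr-11(13)-en-12,6-olide (CNP0219035.1)
Conditions: dimethyldioxirane, acetone/CH2Cl2, −20 °C
Reagents that add atoms: dimethyldioxirane, CC1(C)OO1
Why: Concerted, stereospecific epoxidation by a dioxirane turns the Z-olefin into the cis-epoxide and prefers the electron-rich trisubstituted olefin over the methylene lactone. The face (1R,10S) is expected from attack on the outer face of the olefin in the lactone-fused ring, and the neutral, non-nucleophilic medium spares the β-hydroxy ketone and the new β,γ-epoxy ketone.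

## Compound list

1 | but-3-yn-1-ol | C#CCCO | starting material
2 | tert-butyl(but-3-yn-1-yloxy)dimethylsilane | C#CCCO[Si](C)(C)C(C)(C)C | intermediate
3 | {4-[(tert-butyldimethylsilyl)oxy]but-1-yn-1-yl}lithium (formed in situ) | [Li]C#CCCO[Si](C)(C)C(C)(C)C | intermediate
4 | methyl 5-[(tert-butyldimethylsilyl)oxy]pent-2-ynoate | COC(=O)C#CCCO[Si](C)(C)C(C)(C)C | intermediate
5 | methyl (2Z)-5-[(tert-butyldimethylsilyl)oxy]-3-methylpent-2-enoate | COC(=O)/C=C(C)\CCO[Si](C)(C)C(C)(C)C | intermediate
6 | (2Z)-5-[(tert-butyldimethylsilyl)oxy]-3-methylpent-2-en-1-ol | OC/C=C(C)\CCO[Si](C)(C)C(C)(C)C | intermediate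
7 | [(3Z)-5-bromo-3-methylpent-3-en-1-yl]oxy(tert-butyl)dimethylsilane | BrC/C=C(C)\CCO[Si](C)(C)C(C)(C)C | intermediate
8 | 1,3-dithiane | C1CSCSC1 | starting material
9 | triphenylcarbenium tetrafluoroborate | [C+](c1ccccc1)(c1ccccc1)c1ccccc1.F[B-](F)(F)F | starting material
10 | 1,3-dithian-2-ylium tetrafluoroborate | [CH+]1SCCCS1.F[B-](F)(F)F | intermediate
11 | (5R)-5-(hydroxymethyl)oxolan-2-one | O=C1CC[C@H](CO)O1 | starting material
12 | (5R)-5-{[(triethylsilyl)oxy]methyl}oxolan-2-one | O=C1CC[C@H](CO[Si](CC)(CC)CC)O1 | intermediate
13 | triethyl{[(2R)-5-[(trimethylsilyl)oxy]-2,3-dihydrofuran-2-yl]methoxy}silane (formed in situ) | C[Si](C)(C)OC1=CC[C@H](CO[Si](CC)(CC)CC)O1 | intermediate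
14 | (3S,5R)-3-(1,3-dithian-2-yl)-5-{[(triethylsilyl)oxy]methyl}oxolan-2-one | O=C1[C@@H](C2SCCCS2)C[C@H](CO[Si](CC)(CC)CC)O1 | intermediate
15 | (2S,4R)-2-(1,3-dithian-2-yl)-5-[(triethylsilyl)oxy]pentane-1,4-diol | OC[C@@H](C1SCCCS1)C[C@@H](O)CO[Si](CC)(CC)CC | intermediate
16 | (2R,4S)-5-[(tert-butyldiphenylsilyl)oxy]-4-(1,3-dithian-2-yl)-1-[(triethylsilyl)oxy]pentan-2-ol (formed in situ) | CC(C)(C)[Si](c1ccccc1)(c1ccccc1)OC[C@@H](C1SCCCS1)C[C@@H](O)CO[Si](CC)(CC)CC | intermediate
17 | 2-[(2S,4R)-1-[(tert-butyldiphenylsilyl)oxy]-4,5-bis[(triethylsilyl)oxy]pentan-2-yl]-1,3-dithiane | CC(C)(C)[Si](c1ccccc1)(c1ccccc1)OC[C@@H](C1SCCCS1)C[C@@H](O[Si](CC)(CC)CC)CO[Si](CC)(CC)CC | intermediate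
18 | 2-lithio derivative of 17 (lithium on C2 of the dithiane; formed in situ) | [Li]C1(SCCCS1)[C@H](CO[Si](c1ccccc1)(c1ccccc1)C(C)(C)C)C[C@@H](O[Si](CC)(CC)CC)CO[Si](CC)(CC)CC | intermediate
19 | 2-[(2S,4R)-1-[(tert-butyldiphenylsilyl)oxy]-4,5-bis[(triethylsilyl)oxy]pentan-2-yl]-2-[(2Z)-5-[(tert-butyldimethylsilyl)oxy]-3-methylpent-2-en-1-yl]-1,3-dithiane | CC(C)(C)[Si](C)(C)OCC/C(C)=C\CC1(SCCCS1)[C@H](CO[Si](c1ccccc1)(c1ccccc1)C(C)(C)C)C[C@@H](O[Si](CC)(CC)CC)CO[Si](CC)(CC)CC | intermediate
20 | (2R,4S)-4-{2-[(2Z)-5-[(tert-butyldimethylsilyl)oxy]-3-methylpent-2-en-1-yl]-1,3-dithian-2-yl}-5-[(tert-butyldiphenylsilyl)oxy]-2-[(triethylsilyl)oxy]pentanal | CC(C)(C)[Si](C)(C)OCC/C(C)=C\CC1(SCCCS1)[C@H](CO[Si](c1ccccc1)(c1ccccc1)C(C)(C)C)C[C@@H](O[Si](CC)(CC)CC)C=O | intermediate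
21 | methyl (3RS,4R,6S)-6-{2-[(2Z)-5-[(tert-butyldimethylsilyl)oxy]-3-methylpent-2-en-1-yl]-1,3-dithian-2-yl}-7-[(tert-butyldiphenylsilyl)oxy]-3-hydroxy-2-methylidene-4-[(triethylsilyl)oxy]heptanoate | CC(C)(C)[Si](C)(C)OCC/C(C)=C\CC1(SCCCS1)[C@H](CO[Si](c1ccccc1)(c1ccccc1)C(C)(C)C)C[C@@H](O[Si](CC)(CC)CC)C(O)C(=C)C(=O)OC | intermediate
22 | methyl (3RS,4R,6S)-6-{2-[(2Z)-5-[(tert-butyldimethylsilyl)oxy]-3-methylpent-2-en-1-yl]-1,3-dithian-2-yl}-7-[(tert-butyldiphenylsilyl)oxy]-3,4-dihydroxy-2-methylideneheptanoate (formed in situ) | CC(C)(C)[Si](C)(C)OCC/C(C)=C\CC1(SCCCS1)[C@H](CO[Si](c1ccccc1)(c1ccccc1)C(C)(C)C)C[C@@H](O)C(O)C(=C)C(=O)OC | intermediate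
23 | (4RS,5R)-5-[(2S)-2-{2-[(2Z)-5-[(tert-butyldimethylsilyl)oxy]-3-methylpent-2-en-1-yl]-1,3-dithian-2-yl}-3-[(tert-butyldiphenylsilyl)oxy]propyl]-4-hydroxy-3-methylideneoxolan-2-one | CC(C)(C)[Si](C)(C)OCC/C(C)=C\CC1(SCCCS1)[C@H](CO[Si](c1ccccc1)(c1ccccc1)C(C)(C)C)C[C@H]1OC(=O)C(=C)C1O | intermediate
24 | methanesulfonate of 23 at the ring hydroxyl (formed in situ) | CC(C)(C)[Si](C)(C)OCC/C(C)=C\CC1(SCCCS1)[C@H](CO[Si](c1ccccc1)(c1ccccc1)C(C)(C)C)C[C@H]1OC(=O)C(=C)C1OS(C)(=O)=O | intermediate
25 | (5R)-3-(bromomethyl)-5-[(2S)-2-{2-[(2Z)-5-[(tert-butyldimethylsilyl)oxy]-3-methylpent-2-en-1-yl]-1,3-dithian-2-yl}-3-[(tert-butyldiphenylsilyl)oxy]propyl]furan-2(5H)-one | CC(C)(C)[Si](C)(C)OCC/C(C)=C\CC1(SCCCS1)[C@H](CO[Si](c1ccccc1)(c1ccccc1)C(C)(C)C)C[C@H]1OC(=O)C(CBr)=C1 | intermediate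
26 | (5R)-3-(bromomethyl)-5-[(2S)-3-[(tert-butyldiphenylsilyl)oxy]-2-{2-[(2Z)-5-hydroxy-3-methylpent-2-en-1-yl]-1,3-dithian-2-yl}propyl]furan-2(5H)-one | OCC/C(C)=C\CC1(SCCCS1)[C@H](CO[Si](c1ccccc1)(c1ccccc1)C(C)(C)C)C[C@H]1OC(=O)C(CBr)=C1 | intermediate
27 | (3Z)-5-{2-[(2S)-1-[(2R)-4-(bromomethyl)-5-oxo-2,5-dihydrofuran-2-yl]-3-[(tert-butyldiphenylsilyl)oxy]propan-2-yl]-1,3-dithian-2-yl}-3-methylpent-3-enal | O=CC/C(C)=C\CC1(SCCCS1)[C@H](CO[Si](c1ccccc1)(c1ccccc1)C(C)(C)C)C[C@H]1OC(=O)C(CBr)=C1 | intermediate
28 | allylindium dibromide from 27 (indium on C13 in place of bromine, formulated as the monomer; formed in situ) | O=CC/C(C)=C\CC1(SCCCS1)[C@H](CO[Si](c1ccccc1)(c1ccccc1)C(C)(C)C)C[C@H]1OC(=O)C(C[In](Br)Br)=C1 | intermediate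
29 | (1(10)Z,4S,6R,7R,8S)-15-[(tert-butyldiphenylsilyl)oxy]-8-hydroxy-3,3-(propane-1,3-diyldisulfanediyl)germacra-1(10),11(13)-dien-12,6-olide (8α-alcohol) | C=C1C(=O)O[C@@H]2C[C@@H](CO[Si](c3ccccc3)(c3ccccc3)C(C)(C)C)C3(SCCCS3)C/C=C(C)\C[C@H](O)[C@@H]12 | intermediate
30 | (2R)-2-methylbutanoic acid | CC[C@@H](C)C(=O)O | starting material
31 | (1(10)Z,4S,6R,7S,8R)-15-[(tert-butyldiphenylsilyl)oxy]-8-{[(2R)-2-methylbutanoyl]oxy}-3,3-(propane-1,3-diyldisulfanediyl)germacra-1(10),11(13)-dien-12,6-olide | C=C1C(=O)O[C@@H]2C[C@@H](CO[Si](c3ccccc3)(c3ccccc3)C(C)(C)C)C3(SCCCS3)C/C=C(C)\C[C@@H](OC(=O)[C@H](C)CC)[C@@H]12 | intermediate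
32 | (1(10)Z,4S,6R,7S,8R)-15-hydroxy-8-{[(2R)-2-methylbutanoyl]oxy}-3,3-(propane-1,3-diyldisulfanediyl)germacra-1(10),11(13)-dien-12,6-olide | C=C1C(=O)O[C@@H]2C[C@@H](CO)C3(SCCCS3)C/C=C(C)\C[C@@H](OC(=O)[C@H](C)CC)[C@@H]12 | intermediate
33 | (1(10)Z,4S,6R,7S,8R)-15-hydroxy-8-{[(2R)-2-methylbutanoyl]oxy}-3-oxogermacra-1(10),11(13)-dien-12,6-olide | C=C1C(=O)O[C@@H]2C[C@@H](CO)C(=O)C/C=C(C)\C[C@@H](OC(=O)[C@H](C)CC)[C@@H]12 | intermediate
34 | (1R,4S,6R,7S,8R,10S)-1,10-epoxy-15-hydroxy-8-{[(2R)-2-methylbutanoyl]oxy}-3-oxogermacr-11(13)-en-12,6-olide (CNP0219035.1) | C=C1C(=O)O[C@@H]2C[C@@H](CO)C(=O)C[C@H]3O[C@@]3(C)C[C@@H](OC(=O)[C@H](C)CC)[C@@H]12 | target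

## Step count and least certain steps

Total: 22 steps. Longest linear sequence: 17 steps (steps 1–5 and 11–22, from but-3-yn-1-ol); the chiral-pool branch (steps 7–10, then 11–22) is 16 steps.

**Step 18 (key step).**
- What may go wrong: ring closure may lose to intermolecular addition or to protonation of the allylindium in the aqueous medium. The β,γ-unsaturated aldehyde may move into conjugation before it is captured. Strain in the forming ten-membered ring may pull the addition away from the chair and give mixtures at C8, or make the α-carbon C13 compete with C7.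
- Fallback: starting again from 27, the nucleophile would be generated away from water. Two equivalents of divalent chromium (CrCl2, anhydrous THF, high dilution) reduce the bromide, and the trivalent allylchromium closes the ring in a Nozaki–Hiyama reaction, a method with a record in medium-ring closures and a strong preference for the chair. It returns to 29 and makes no new compound (F0).

**Step 19.**
- What may go wrong: the activated C8 oxygen has β-hydrogens on C7 and C9 that are both allylic, so elimination may compete with substitution. The hindered alcohol and the weakly acidic aliphatic acid may also make the Mitsunobu reaction slow.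
- Fallback: from 29, chloromethanesulfonyl chloride and pyridine would give the 8-O-chloromethanesulfonyl derivative F1. Heating F1 with 30, Cs2CO3 and 18-crown-6 in toluene would displace the sulfonate with inversion and rejoin the route at 31.

**Step 22.**
- What may go wrong: poor facial selectivity, because the face of the olefin is chosen only by the conformation of the ring; some oxidation of the methylene lactone is also possible.
- Fallback: from 33, substrate control would be replaced by reagent control. A chiral dioxirane would be generated from a fructose-derived ketone and KHSO5 (Shi epoxidation, run at the low end of its pH range because of the β-hydroxy ketone), using the ketone enantiomer that matches the required face. It returns to 34 and makes no new compound (F0).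

**Step 8.**
- What may go wrong: incomplete anti selectivity at C4, sluggish reaction of the sparingly soluble carbenium salt, or loss of the triethylsilyl ether to the boron trifluoride that is liberated.
- Fallback: from 12, C3 would be brought in at the alcohol level.
  - The lithium enolate of 12 (LiN(iPr)2, THF, −78 °C) would be alkylated with benzyl chloromethyl ether anti to the C6 side chain to give the trans lactone (3R,5R)-3-[(benzyloxy)methyl]-5-{[(triethylsilyl)oxy]methyl}oxolan-2-one F2.
  - LiBH4 would open it to the diol F3.
  - The two-stage silylation of step 10 would give the fully silylated benzyl ether F4.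
  - Hydrogenolysis (H2, Pd/C, EtOAc) would free the primary alcohol F5.
  - Dess–Martin oxidation would give the aldehyde F6.
  - Propane-1,3-dithiol with MgBr2·OEt2 would convert F6 into 17, where the route is rejoined.

**Step 12.**
- What may go wrong: incomplete cleavage of the primary triethylsilyl ether, or concurrent loss of the secondary one at C6, under the Swern conditions.
- Fallback: from 19, deprotection and oxidation would be separated. Mild acid (PPTS, MeOH/CH2Cl2, −10 °C) would remove the primary triethylsilyl ether alone to give the primary alcohol F7, and Dess–Martin periodinane would oxidise F7 to 20.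

## Further compounds

F1 | step 19 | 8-O-chloromethanesulfonyl derivative of 29 (8α, configuration of 29 retained) | C=C1C(=O)O[C@@H]2C[C@@H](CO[Si](c3ccccc3)(c3ccccc3)C(C)(C)C)C3(SCCCS3)C/C=C(C)\C[C@H](OS(=O)(=O)CCl)[C@@H]12
F2 | step 8 | (3R,5R)-3-[(benzyloxy)methyl]-5-{[(triethylsilyl)oxy]methyl}oxolan-2-one | O=C1[C@@H](COCc2ccccc2)C[C@H](CO[Si](CC)(CC)CC)O1
F3 | step 8 | (2S,4R)-2-[(benzyloxy)methyl]-5-[(triethylsilyl)oxy]pentane-1,4-diol | OC[C@@H](COCc1ccccc1)C[C@@H](O)CO[Si](CC)(CC)CC
F4 | step 8 | benzyl ether analogue of 17 (benzyloxymethyl in place of the dithianyl group) | CC(C)(C)[Si](c1ccccc1)(c1ccccc1)OC[C@@H](COCc1ccccc1)C[C@@H](O[Si](CC)(CC)CC)CO[Si](CC)(CC)CC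
F5 | step 8 | primary alcohol from F4 (hydroxymethyl in place of the dithianyl group of 17) | CC(C)(C)[Si](c1ccccc1)(c1ccccc1)OC[C@@H](CO)C[C@@H](O[Si](CC)(CC)CC)CO[Si](CC)(CC)CC
F6 | step 8 | aldehyde from F5 (formyl in place of the dithianyl group of 17) | CC(C)(C)[Si](c1ccccc1)(c1ccccc1)OC[C@@H](C=O)C[C@@H](O[Si](CC)(CC)CC)CO[Si](CC)(CC)CC
F7 | step 12 | primary alcohol from 19 (C7 hydroxyl free, other silyl ethers kept) | CC(C)(C)[Si](C)(C)OCC/C(C)=C\CC1(SCCCS1)[C@H](CO[Si](c1ccccc1)(c1ccccc1)C(C)(C)C)C[C@@H](O[Si](CC)(CC)CC)CO
F0 | step 18 | none | none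
F0 | step 22 | none | none
A1 | alternative 1 | cyclopropanol aldehyde (cyclopropan-1-ol across C3/C4/C5, aldehyde at C6, ester at C8, silyl ethers at C12 and C15) | O=C[C@H](C(=C)CO[Si](C)(C)C(C)(C)C)[C@H](OC(=O)[C@H](C)CC)C/C(C)=C\CC1(O)C[C@H]1CO[Si](C)(C)C(C)(C)C
A2 | alternative 1 | ten-membered γ-hydroxy ketone | C=C(CO[Si](C)(C)C(C)(C)C)[C@H]1[C@H](O)C[C@@H](CO[Si](C)(C)C(C)(C)C)C(=O)C/C=C(C)\C[C@H]1OC(=O)[C@H](C)CC
A3 | alternative 2 | bicyclic diene lactone with the tetrasubstituted C3=C8 olefin | C=C1C(=O)O[C@@H]2C[C@@H](CO[Si](C)(C)C(C)(C)C)C3=C(CC(C)=CC3)[C@@H]12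
A4 | alternative 2 | Z-cyclodecene-3,8-dione lactone | C=C1C(=O)O[C@@H]2C[C@@H](CO[Si](C)(C)C(C)(C)C)C(=O)C/C=C(C)\CC(=O)[C@@H]12
A5 | alternative 3 | lactone aldehyde with a pinacol boronate at C1 (configuration at C1 chosen for the transfer) | O=C[C@H]1CC(=O)O[C@@H]1C[C@@H](CO[Si](C)(C)C(C)(C)C)C2(SCCCS2)CC(B3OC(C)(C)C(C)(C)O3)C(C)=C
A6 | alternative 3 | ten-membered Z-homoallylic alcohol lactone | C1C(=O)O[C@@H]2C[C@@H](CO[Si](C)(C)C(C)(C)C)C3(SCCCS3)C/C=C(C)\C[C@@H](O)[C@@H]12
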